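**Strategy.** Daucane numbering: C1 (methyl-bearing ring-fusion carbon), C5 (ring-fusion CH), C6 (aroyloxy carbon), C8/C9 (epoxide), C10 (carbinol). The seven-membered ring is read as a two-carbon unit C9–C10 spanning the termini C1 and C8 of the five-carbon chain C1–C5–C6–C7–C8. A rhodium-catalysed (5+2) cycloaddition of acetylene with a donor–acceptor vinylcyclopropane, a 6-siloxy-6-propenylbicyclo[3.1.0]hexan-2-one that already holds the cyclopentane, cleaves C1–C6 and forms C1–C10 and C8–C9 in one operation. Ring-fusion inversion, stereocontrolled reductions, isopropyl addition, a Schenck ene transposition and epoxidation complete the target.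

Key step: step 6

Remark on numbering: all intermediates carry the daucane numbers (C1/C5 ring fusion, C2–C4 cyclopentane, C6–C10 cycloheptane); α is the face of the C1 methyl group, β the opposite face.
Remark on reagents: diazoethane (7) is taken as a freshly prepared ethereal solution from commercial N-ethyl-N-nitrosourea and aqueous KOH.

Step 1
Reactants: 1 methyl (3R)-3-(tert-butyldimethylsilyloxy)-5-oxo-6-(triphenyl-λ5-phosphanylidene)hexanoate; 2 acetaldehyde
Product: 3 methyl (3R,6E)-3-(tert-butyldimethylsilyloxy)-5-oxooct-6-enoate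
Conditions: CH3CHO (5 equiv.), toluene, 60 °C, sealed tube
Reagents that add atoms: none
Why: Wittig olefination of a stabilised acyl ylide with an aliphatic aldehyde should give the (E)-enone, and the carbinol stereocentre is not touched.

Step 2
Reactants: 3 methyl (3R,6E)-3-(tert-butyldimethylsilyloxy)-5-oxooct-6-enoate
Product: 4 (3R,6E)-3-(tert-butyldimethylsilyloxy)-5-oxooct-6-enoic acid
Conditions: pig liver esterase, pH 7.2 phosphate buffer, acetone (10%), 25 °C
Reagents that add atoms: water, O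
Why: Enzymatic ester hydrolysis at neutral pH should free the acid without β-elimination of the silyloxy ketone or addition to the enone.

Step 3
Reactants: 4 (3R,6E)-3-(tert-butyldimethylsilyloxy)-5-oxooct-6-enoic acid
Product: 6 (3S,4Z,6E)-3,5-bis(tert-butyldimethylsilyloxy)octa-4,6-dienoic acid, via silyl ester 5 (not isolated)
Conditions: TBSOTf (2.4 equiv.), Et3N, CH2Cl2, −78 → 0 °C; then aq. NaHCO3, THF, 23 °C
Reagents that add atoms: tert-butyldimethylsilyl trifluoromethanesulfonate, CC(C)(C)[Si](C)(C)OS(=O)(=O)C(F)(F)F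
Why: Soft enolisation (silyl triflate and amine) should remove the α′ proton of the enone to give the cross-conjugated 2-siloxydiene with Z geometry (C4 cis to oxygen, the bulky C4 avoiding the propenyl group), and the labile silyl ester is hydrolysed on mild aqueous treatment.

Step 4
Reactants: 6 (3S,4Z,6E)-3,5-bis(tert-butyldimethylsilyloxy)octa-4,6-dienoic acid; 7 diazoethane
Product: 9 (5S,6Z,8E)-5,7-bis(tert-butyldimethylsilyloxy)-2-diazodeca-6,8-dien-3-one, via mixed anhydride 8 (not isolated)
Conditions: i-BuOCOCl, N-methylmorpholine, THF, −20 °C; then CH3CHN2 (3 equiv.), Et2O, −20 → 0 °C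
Reagents that add atoms: none
Why: Acylation of a diazoalkane by a mixed carbonic anhydride (the diazoketone synthesis of the Arndt–Eistert sequence) runs under neutral conditions that should spare the silyl dienol ether.

Step 5
Reactants: 9 (5S,6Z,8E)-5,7-bis(tert-butyldimethylsilyloxy)-2-diazodeca-6,8-dien-3-one
Product: 10 4α,6-bis(tert-butyldimethylsilyloxy)-1α-methyl-6-[(E)-prop-1-enyl]bicyclo[3.1.0]hexan-2-one (cyclopropane carbon C6 on the β face, 6-siloxy endo, propenyl exo, 5α-H)
Conditions: Cu(acac)2 (5 mol %), toluene, 85 °C, slow addition of 9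
Reagents that add atoms: none
Why: Intramolecular cyclopropanation of the electron-rich silyl enol ether by the copper carbenoid closes the five-membered ring; allylic 1,3-strain with the cis siloxy group keeps C4–H in the alkene plane so the 4-silyloxy group ends anti to the cyclopropane, and stereospecific addition to the Z enol ether places the 6-siloxy group endo and the propenyl group exo, which sets C1, C5 and C6 from C4.

Step 6
Reactants: 10 4α,6-bis(tert-butyldimethylsilyloxy)-1α-methyl-6-[(E)-prop-1-enyl]bicyclo[3.1.0]hexan-2-one; 11 acetylene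
Product: 13 cis-fused 4α-(tert-butyldimethylsilyloxy)-1α,8β-dimethylbicyclo[5.3.0]dec-9-ene-2,6-dione (5α-H), via silyl enol ether 12 (not isolated)
Conditions: [Rh(CO)2Cl]2 (5 mol %), HC≡CH (1 atm), ClCH2CH2Cl, 60 °C; then 0.5 M aq. HCl, THF, 0 °C
Reagents that add atoms: none
Why: Monovalent rhodium bound to the exo propenyl group opens the donor–acceptor C1–C6 bond of the cyclopropane (siloxy donor on C6, C2 ketone acceptor on C1) to a trivalent rhodacyclohexene, acetylene inserts into the Rh–C8 bond (C8–C9 formed), and C(sp3)–C(sp2) reductive elimination at C1 forms C1–C10. The closest known reaction type is the intermolecular rhodium-catalysed (5+2) cycloaddition of 1-siloxy-1-vinylcyclopropanes with alkynes, which delivers the ring as its silyl enol ether. The cycloheptadiene is closed by this two-bond (5+2) annulation (insertion, then ring-contracting reductive elimination from an eight-membered rhodacycle), with the cyclopentane carried through intact. C1 reacts with retention, so C10 takes the place of C6 (cis ring fusion at this stage), and C8 is set by the E geometry of the propenyl group in the s-cis conformer together with bond formation on the rhodium face, which should put C8–H on the α face, syn to the C1 methyl. The step needs cleavage of C1–C6 rather than C5–C6, which the push–pull polarisation of that bond and the enolate character of the Rh–C1 bond should secure, and it needs acetylene to add faster than it oligomerises, hence 1 atm only. Dilute acid then hydrolyses the enol ether and should leave the secondary silyl ether.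

Step 7
Reactants: 13 cis-fused 4α-(tert-butyldimethylsilyloxy)-1α,8β-dimethylbicyclo[5.3.0]dec-9-ene-2,6-dione
Product: 14 4α-(tert-butyldimethylsilyloxy)-1α,8β-dimethyl-2,6-bis(trimethylsilyloxy)bicyclo[5.3.0]deca-2,5,9-triene
Conditions: Me3SiCl, NaI, Et3N, MeCN, 23 °C
Reagents that add atoms: chlorotrimethylsilane, C[Si](C)(C)Cl
Why: Equilibrating silylation with iodotrimethylsilane made in situ should give the more substituted C5=C6 enol ether of the ring ketone (and the only possible C2=C3 ether), which makes C5 trigonal.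

Step 8
Reactants: 14 4α-(tert-butyldimethylsilyloxy)-1α,8β-dimethyl-2,6-bis(trimethylsilyloxy)bicyclo[5.3.0]deca-2,5,9-triene
Product: 16 trans-fused 4α-(tert-butyldimethylsilyloxy)-1α,8β-dimethylbicyclo[5.3.0]dec-9-ene-2α,6α-diol (5β-H), via trans-diketone 15 (not isolated)
Conditions: Bu4NF, AcOH, THF, −78 °C; then CeCl3·7H2O, NaBH4, MeOH, −78 → −40 °C
Reagents that add atoms: none
Why: Fluoride frees the enolates at −78 °C and buffered C-protonation at C5 should occur on the β face, because the 1α-methyl and 4α-silyloxy groups flank the α face, giving the trans ring fusion kinetically; Luche reduction in the same flask then adds hydride anti to the axial C1 methyl at both carbonyls (2α-OH, 6α-OH) before C5 can equilibrate.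

Step 9
Reactants: 16 trans-fused 4α-(tert-butyldimethylsilyloxy)-1α,8β-dimethylbicyclo[5.3.0]dec-9-ene-2α,6α-diol; 17 4-methoxybenzoic acid
Product: 18 4α-(tert-butyldimethylsilyloxy)-2α-hydroxy-1α,8β-dimethylbicyclo[5.3.0]dec-9-en-6β-yl 4-methoxybenzoate
Conditions: 17 (1.5 equiv.), PPh3, DIAD, toluene, 0 → 23 °C
Reagents that add atoms: none
Why: Mitsunobu esterification should invert the less hindered C6 carbinol (carboxylate enters from the open β face) to the 6β ester, while the neopentyl C2 hydroxyl does not react.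

Step 10
Reactants: 18 4α-(tert-butyldimethylsilyloxy)-2α-hydroxy-1α,8β-dimethylbicyclo[5.3.0]dec-9-en-6β-yl 4-methoxybenzoate
Product: 19 2α-acetoxy-4α-(tert-butyldimethylsilyloxy)-1α,8β-dimethylbicyclo[5.3.0]dec-9-en-6β-yl 4-methoxybenzoate
Conditions: Ac2O, DMAP, pyridine, CH2Cl2, 23 °C
Reagents that add atoms: acetic anhydride, CC(=O)OC(C)=O
Why: DMAP-catalysed acylation should acetylate the remaining hindered secondary alcohol with retention.

Step 11
Reactants: 19 2α-acetoxy-4α-(tert-butyldimethylsilyloxy)-1α,8β-dimethylbicyclo[5.3.0]dec-9-en-6β-yl 4-methoxybenzoate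
Product: 20 2α-acetoxy-4α-hydroxy-1α,8β-dimethylbicyclo[5.3.0]dec-9-en-6β-yl 4-methoxybenzoate
Conditions: HF·pyridine, pyridine, THF, 0 → 23 °C
Reagents that add atoms: none
Why: Buffered fluoride cleaves the secondary silyl ether, and the weakly acidic medium should prevent acyl migration to the freed hydroxyl.

Step 12
Reactants: 20 2α-acetoxy-4α-hydroxy-1α,8β-dimethylbicyclo[5.3.0]dec-9-en-6β-yl 4-methoxybenzoate
Product: 21 2α-acetoxy-1α,8β-dimethyl-4-oxobicyclo[5.3.0]dec-9-en-6β-yl 4-methoxybenzoate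
Conditions: Dess–Martin periodinane, NaHCO3, CH2Cl2, 0 → 23 °C
Reagents that add atoms: none
Why: Dess–Martin oxidation under buffered neutral conditions should give the ketone without β-elimination of the two acyloxy groups.

Step 13
Reactants: 21 2α-acetoxy-1α,8β-dimethyl-4-oxobicyclo[5.3.0]dec-9-en-6β-yl 4-methoxybenzoate
Product: 22 2α-acetoxy-4α-hydroxy-4β-isopropyl-1α,8β-dimethylbicyclo[5.3.0]dec-9-en-6β-yl 4-methoxybenzoate
Conditions: i-PrMgCl, CeCl3, THF, −78 °C
Reagents that add atoms: isopropylmagnesium chloride, CC(C)[Mg]Cl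
Why: The weakly basic organocerium reagent adds to enolisable ketones without elimination and faster than to esters, and attack on the C4 carbonyl of the trans-fused bicycle should come from the β face, anti to the axial C1 methyl, the 2α-acetate and the C5–C6 bond, giving the 4α-hydroxy-4β-isopropyl centre.

Step 14
Reactants: 22 2α-acetoxy-4α-hydroxy-4β-isopropyl-1α,8β-dimethylbicyclo[5.3.0]dec-9-en-6β-yl 4-methoxybenzoate
Product: 24 2α-acetoxy-4α,10α-dihydroxy-4β-isopropyl-1α,8-dimethylbicyclo[5.3.0]dec-8-en-6β-yl 4-methoxybenzoate, via hydroperoxide 23 (not isolated)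
Conditions: O2, hν (visible), tetraphenylporphyrin (cat.), CH2Cl2, 0 °C; then PPh3, 0 °C
Reagents that add atoms: dioxygen, O=O
Why: In the Schenck ene reaction of singlet oxygen the only allylic hydrogen is the α-oriented C8–H, so the suprafacial process should place the hydroperoxide on C10 on the α face and move the double bond to C8=C9; triphenylphosphine reduces the hydroperoxide to the alcohol.

Step 15
Reactants: 24 2α-acetoxy-4α,10α-dihydroxy-4β-isopropyl-1α,8-dimethylbicyclo[5.3.0]dec-8-en-6β-yl 4-methoxybenzoate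
Product: 25 CNP0371526.1 (2α-acetoxy-8β,9β-epoxy-4α,10α-dihydroxy-4β-isopropyl-1α,8α-dimethylbicyclo[5.3.0]decan-6β-yl 4-methoxybenzoate)
Conditions: dimethyldioxirane, acetone, 0 °C
Reagents that add atoms: dimethyldioxirane, CC1(C)OO1
Why: Epoxidation of the trisubstituted C8=C9 alkene by the dioxirane in acetone (weak hydroxyl direction) should follow steric approach control from the β face, opposite the axial C1 methyl and the 10α-hydroxyl, giving the β-epoxide.

**Compound list**

1 | methyl (3R)-3-(tert-butyldimethylsilyloxy)-5-oxo-6-(triphenyl-λ5-phosphanylidene)hexanoate | COC(=O)C[C@H](O[Si](C)(C)C(C)(C)C)CC(=O)C=P(c1ccccc1)(c1ccccc1)c1ccccc1 | starting material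
2 | acetaldehyde | CC=O | starting material
3 | methyl (3R,6E)-3-(tert-butyldimethylsilyloxy)-5-oxooct-6-enoate | COC(=O)C[C@H](O[Si](C)(C)C(C)(C)C)CC(=O)/C=C/C | intermediate
4 | (3R,6E)-3-(tert-butyldimethylsilyloxy)-5-oxooct-6-enoic acid | OC(=O)C[C@H](O[Si](C)(C)C(C)(C)C)CC(=O)/C=C/C | intermediate
5 | tert-butyldimethylsilyl (3S,4Z,6E)-3,5-bis(tert-butyldimethylsilyloxy)octa-4,6-dienoate | CC(C)(C)[Si](C)(C)OC(=O)C[C@H](O[Si](C)(C)C(C)(C)C)/C=C(\O[Si](C)(C)C(C)(C)C)/C=C/C | intermediate (not isolated)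
6 | (3S,4Z,6E)-3,5-bis(tert-butyldimethylsilyloxy)octa-4,6-dienoic acid | OC(=O)C[C@H](O[Si](C)(C)C(C)(C)C)/C=C(\O[Si](C)(C)C(C)(C)C)/C=C/C | intermediate
7 | diazoethane | CC=[N+]=[N-] | starting material (prepared just before use, see remark)
8 | isobutyl carbonic anhydride of acid 6 | CC(C)COC(=O)OC(=O)C[C@H](O[Si](C)(C)C(C)(C)C)/C=C(\O[Si](C)(C)C(C)(C)C)/C=C/C | intermediate (not isolated)
9 | (5S,6Z,8E)-5,7-bis(tert-butyldimethylsilyloxy)-2-diazodeca-6,8-dien-3-one | CC(=[N+]=[N-])C(=O)C[C@H](O[Si](C)(C)C(C)(C)C)/C=C(\O[Si](C)(C)C(C)(C)C)/C=C/C | intermediate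
10 | 4α,6-bis(tert-butyldimethylsilyloxy)-1α-methyl-6-[(E)-prop-1-enyl]bicyclo[3.1.0]hexan-2-one (C6 on β face, 6-siloxy endo, 5α-H) | C/C=C/[C@@]1(O[Si](C)(C)C(C)(C)C)[C@@H]2[C@@H](O[Si](C)(C)C(C)(C)C)CC(=O)[C@]12C | intermediate
11 | acetylene | C#C | starting material
12 | cis-fused 4α,6-bis(tert-butyldimethylsilyloxy)-1α,8β-dimethylbicyclo[5.3.0]deca-6,9-dien-2-one (5α-H) | CC(C)(C)[Si](C)(C)OC1=C[C@@H](C)C=C[C@]2(C)[C@H]1[C@@H](O[Si](C)(C)C(C)(C)C)CC2=O | intermediate (not isolated)
13 | cis-fused 4α-(tert-butyldimethylsilyloxy)-1α,8β-dimethylbicyclo[5.3.0]dec-9-ene-2,6-dione (5α-H) | O=C1C[C@@H](C)C=C[C@]2(C)[C@H]1[C@@H](O[Si](C)(C)C(C)(C)C)CC2=O | intermediate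
14 | 4α-(tert-butyldimethylsilyloxy)-1α,8β-dimethyl-2,6-bis(trimethylsilyloxy)bicyclo[5.3.0]deca-2,5,9-triene | C[Si](C)(C)OC1=C2[C@@H](O[Si](C)(C)C(C)(C)C)C=C(O[Si](C)(C)C)[C@]2(C)C=C[C@H](C)C1 | intermediate
15 | trans-fused 4α-(tert-butyldimethylsilyloxy)-1α,8β-dimethylbicyclo[5.3.0]dec-9-ene-2,6-dione (5β-H) | O=C1C[C@@H](C)C=C[C@]2(C)[C@@H]1[C@@H](O[Si](C)(C)C(C)(C)C)CC2=O | intermediate (not isolated)
16 | trans-fused 4α-(tert-butyldimethylsilyloxy)-1α,8β-dimethylbicyclo[5.3.0]dec-9-ene-2α,6α-diol (5β-H) | O[C@@H]1C[C@@H](C)C=C[C@]2(C)[C@@H]1[C@@H](O[Si](C)(C)C(C)(C)C)C[C@H]2O | intermediate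
17 | 4-methoxybenzoic acid | COc1ccc(C(=O)O)cc1 | starting material
18 | 4α-(tert-butyldimethylsilyloxy)-2α-hydroxy-1α,8β-dimethylbicyclo[5.3.0]dec-9-en-6β-yl 4-methoxybenzoate | COc1ccc(C(=O)O[C@H]2C[C@@H](C)C=C[C@]3(C)[C@@H]2[C@@H](O[Si](C)(C)C(C)(C)C)C[C@H]3O)cc1 | intermediate
19 | 2α-acetoxy-4α-(tert-butyldimethylsilyloxy)-1α,8β-dimethylbicyclo[5.3.0]dec-9-en-6β-yl 4-methoxybenzoate | COc1ccc(C(=O)O[C@H]2C[C@@H](C)C=C[C@]3(C)[C@@H]2[C@@H](O[Si](C)(C)C(C)(C)C)C[C@H]3OC(C)=O)cc1 | intermediate
20 | 2α-acetoxy-4α-hydroxy-1α,8β-dimethylbicyclo[5.3.0]dec-9-en-6β-yl 4-methoxybenzoate | COc1ccc(C(=O)O[C@H]2C[C@@H](C)C=C[C@]3(C)[C@@H]2[C@@H](O)C[C@H]3OC(C)=O)cc1 | intermediate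
21 | 2α-acetoxy-1α,8β-dimethyl-4-oxobicyclo[5.3.0]dec-9-en-6β-yl 4-methoxybenzoate | COc1ccc(C(=O)O[C@H]2C[C@@H](C)C=C[C@]3(C)[C@@H]2C(=O)C[C@H]3OC(C)=O)cc1 | intermediate
22 | 2α-acetoxy-4α-hydroxy-4β-isopropyl-1α,8β-dimethylbicyclo[5.3.0]dec-9-en-6β-yl 4-methoxybenzoate | COc1ccc(C(=O)O[C@H]2C[C@@H](C)C=C[C@]3(C)[C@@H]2[C@](O)(C(C)C)C[C@H]3OC(C)=O)cc1 | intermediate
23 | 2α-acetoxy-10α-hydroperoxy-4α-hydroxy-4β-isopropyl-1α,8-dimethylbicyclo[5.3.0]dec-8-en-6β-yl 4-methoxybenzoate | COc1ccc(C(=O)O[C@H]2CC(C)=C[C@H](OO)[C@]3(C)[C@@H]2[C@](O)(C(C)C)C[C@H]3OC(C)=O)cc1 | intermediate (not isolated)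
24 | 2α-acetoxy-4α,10α-dihydroxy-4β-isopropyl-1α,8-dimethylbicyclo[5.3.0]dec-8-en-6β-yl 4-methoxybenzoate | COc1ccc(C(=O)O[C@H]2CC(C)=C[C@H](O)[C@]3(C)[C@@H]2[C@](O)(C(C)C)C[C@H]3OC(C)=O)cc1 | intermediate
25 | CNP0371526.1 | COc1ccc(C(=O)O[C@H]2C[C@@]3(C)O[C@H]3[C@H](O)[C@]3(C)[C@@H]2[C@](O)(C(C)C)C[C@H]3OC(C)=O)cc1 | target

**Step count.** Total: 15 steps. Longest linear sequence: 15 steps (1 → 25).

**Steps most likely to fail**

Step 6. Rhodium may insert into the less hindered C5–C6 bond, reductive elimination at the fully substituted C1 may be too slow so that the vinylcyclopropane isomerises instead, or acetylene may oligomerise. The fallback takes the quaternary centre out of the cycloaddition; it sets out from 6 and comes back at 13. Acid 6 is converted as in step 4 into mixed anhydride 8, which with diazomethane gives the terminal diazoketone F1. Cyclopropanation with Cu(acac)2 gives the 1-demethyl vinylcyclopropane F2. Its less hindered, still ketone-activated C1–C6 bond is opened in the same rhodium-catalysed (5+2) reaction with acetylene to give the silyl enol ether F3, which carries C1–H. Deprotonation of the doubly activated C1–H (KHMDS, THF, −78 °C) and methylation with iodomethane on the α face, anti to the C5–C6 bond, gives 12, which is hydrolysed to 13 as in step 6.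

Step 8. Enolisation in step 7 may go toward C7 so that C5 stays cis, the fluoride-generated enolates may lose the 4-silyloxy group by β-elimination, or protonation may occur on the α face or be followed by equilibration to the cis-fused ketone before reduction. The fallback replaces enolate protonation by radical hydrogen transfer; it sets out from 14 and comes back at 16. Phenylselenyl chloride (2 equiv., CH2Cl2, −78 °C) converts 14 into the bis(phenylselanyl) diketone F4, selenium entering C5 from the open β face. Bu3SnH and AIBN (benzene, 80 °C) then deliver hydrogen to the planar C5 radical from the β face (and to C3) without any enolate, and the resulting trans-diketone 15 is reduced at once under the Luche conditions of step 8 to 16.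

Step 14. The ene reaction must take place on the hindered α face of a cis-disubstituted alkene and may be slow, and the more electron-rich trisubstituted alkene of the product may be oxidised further. The fallback moves the oxygen in by an epoxide; it sets out from 22 and comes back at 24. mCPBA epoxidises C9=C10 of 22 on the open β face to the 9β,10β-epoxide F5. Sodium phenylselenide (from PhSeSePh and NaBH4, EtOH) opens it at C9 with inversion to the hydroxy selenide F6. Oxidation with H2O2 and syn elimination of the selenoxide toward the cis C8–H gives the 10β-allylic alcohol F7. MnO2 oxidises it to the enone F8, and Luche reduction, with hydride entering anti to the axial C1 methyl, gives 24 before step 15.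

**Further compounds**

F1 | step 6 | (4S,5Z,7E)-4,6-bis(tert-butyldimethylsilyloxy)-1-diazonona-5,7-dien-2-one | [N-]=[N+]=CC(=O)C[C@H](O[Si](C)(C)C(C)(C)C)/C=C(\O[Si](C)(C)C(C)(C)C)/C=C/C
F2 | step 6 | 4α,6-bis(tert-butyldimethylsilyloxy)-6-[(E)-prop-1-enyl]bicyclo[3.1.0]hexan-2-one (1-demethyl analogue of 10, 1α-H) | C/C=C/[C@@]1(O[Si](C)(C)C(C)(C)C)[C@@H]2[C@@H](O[Si](C)(C)C(C)(C)C)CC(=O)[C@H]12
F3 | step 6 | cis-fused 4α,6-bis(tert-butyldimethylsilyloxy)-8β-methylbicyclo[5.3.0]deca-6,9-dien-2-one (1-demethyl analogue of 12, 1α-H) | CC(C)(C)[Si](C)(C)OC1=C[C@@H](C)C=C[C@@H]2[C@H]1[C@@H](O[Si](C)(C)C(C)(C)C)CC2=O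
F4 | step 8 | 4α-(tert-butyldimethylsilyloxy)-1α,8β-dimethyl-3,5β-bis(phenylselanyl)bicyclo[5.3.0]dec-9-ene-2,6-dione (C3 epimers) | O=C1C[C@@H](C)C=C[C@]2(C)[C@]1([Se]c1ccccc1)[C@@H](O[Si](C)(C)C(C)(C)C)C([Se]c1ccccc1)C2=O
F5 | step 14 | 2α-acetoxy-9β,10β-epoxy-4α-hydroxy-4β-isopropyl-1α,8β-dimethylbicyclo[5.3.0]decan-6β-yl 4-methoxybenzoate | COc1ccc(C(=O)O[C@H]2C[C@@H](C)[C@H]3O[C@H]3[C@]4(C)[C@@H]2[C@](O)(C(C)C)C[C@H]4OC(C)=O)cc1
F6 | step 14 | 2α-acetoxy-4α,10β-dihydroxy-4β-isopropyl-1α,8β-dimethyl-9α-(phenylselanyl)bicyclo[5.3.0]decan-6β-yl 4-methoxybenzoate | COc1ccc(C(=O)O[C@H]2C[C@@H](C)[C@H]([Se]c3ccccc3)[C@@H](O)[C@]3(C)[C@@H]2[C@](O)(C(C)C)C[C@H]3OC(C)=O)cc1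
F7 | step 14 | 2α-acetoxy-4α,10β-dihydroxy-4β-isopropyl-1α,8-dimethylbicyclo[5.3.0]dec-8-en-6β-yl 4-methoxybenzoate (10-epimer of 24) | COc1ccc(C(=O)O[C@H]2CC(C)=C[C@@H](O)[C@]3(C)[C@@H]2[C@](O)(C(C)C)C[C@H]3OC(C)=O)cc1
F8 | step 14 | 2α-acetoxy-4α-hydroxy-4β-isopropyl-1α,8-dimethyl-10-oxobicyclo[5.3.0]dec-8-en-6β-yl 4-methoxybenzoate | COc1ccc(C(=O)O[C@H]2CC(C)=CC(=O)[C@]3(C)[C@@H]2[C@](O)(C(C)C)C[C@H]3OC(C)=O)cc1
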